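## Retrosynthetic overview

1. The ten-membered carbocycle is closed last, at C8–C9, by a SmI2-mediated intramolecular aldol (Reformatsky-type) macrocyclization of an α-bromoketone onto an aldehyde; this also delivers the free C9 hydroxyl.
2. The open chain comes from a zinc Barbier coupling (C3a–C4 bond) of a 3-(bromomethyl)butenolide (western fragment) with a β-acetoxy aldehyde (eastern fragment); this sets C3a and C4 from C11a and gives the α-methylene lactone, and the C4 alcohol is then angeloylated.
3. Western fragment: Evans alkylation (C10), then enantioselective iridium-catalysed 2-(alkoxycarbonyl)allylation of a primary alcohol with lactonization (C11a), then bromination and dehydrobromination.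
4. Eastern fragment: (S)-lactic acid, Seebach alkylation (C6), a terminal alkyne as masked C7 ketone (unmasked late by bromination and gold-catalysed hydration), ozonolysis to the aldehyde.
5. Ring order: γ-lactone first (in the western fragment), ten-membered carbocycle last.

Locants used below: O1, C2 (lactone C=O), C3 (=CH2), C3a, C4 (O-angeloyl), C5, C6 (CH3, OAc), C7 (C=O), C8, C9 (OH), C10 (CH3), C11, C11a (lactone O). The target is 3aS,4S,6R,9S,10R,11aR.

Assumption: the ligand antipode in step 6 is fixed on a test run so that C11a is R; (S)-SEGPHOS is written as the working choice.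

## Route

**Step 1**
Reactants: 1 (4S)-4-benzyl-3-propanoyl-1,3-oxazolidin-2-one
Product: 3 (4S)-4-benzyl-3-[(2R)-2-methylpent-4-enoyl]-1,3-oxazolidin-2-one, via sodium Z-enolate 2 (not isolated)
Conditions: NaN(SiMe3)2, THF, −78 °C; allyl iodide, −78 → −45 °C
Reagents that add atoms: allyl iodide, C=CCI
Why: Evans asymmetric alkylation, in which the chelated Z-enolate is allylated on the face away from the benzyl group, sets the methyl-bearing centre (later C10) as R.

**Step 2**
Reactants: 3 (4S)-4-benzyl-3-[(2R)-2-methylpent-4-enoyl]-1,3-oxazolidin-2-one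
Product: 4 (2R)-2-methylpent-4-en-1-ol
Conditions: LiBH4, MeOH (1 equiv), Et2O, 0 °C
Reagents that add atoms: none
Why: Reductive removal of the auxiliary (hydride attacks the exocyclic imide carbonyl) gives the primary alcohol without touching the α-centre or the alkene.

**Step 3**
Reactants: 4 (2R)-2-methylpent-4-en-1-ol
Product: 5 tert-butyl(dimethyl){[(2R)-2-methylpent-4-en-1-yl]oxy}silane
Conditions: TBSCl, imidazole, CH2Cl2, rt
Reagents that add atoms: tert-butyldimethylsilyl chloride, CC(C)(C)[Si](C)(C)Cl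
Why: Standard silylation gives an ether that survives iridium catalysis, bromine, DBU, zinc and acylation and is later removed by fluoride.

**Step 4**
Reactants: 5 tert-butyl(dimethyl){[(2R)-2-methylpent-4-en-1-yl]oxy}silane
Product: 7 (3R)-4-{[tert-butyl(dimethyl)silyl]oxy}-3-methylbutan-1-ol, via secondary ozonide 6 (not isolated)
Conditions: O3, CH2Cl2, −78 °C; NaBH4, MeOH, −78 → 0 °C
Reagents that add atoms: ozone, [O-][O+]=O
Why: Ozonolysis with hydride work-up removes the terminal carbon and gives the primary alcohol (later C11a) without affecting the stereocentre or the silyl ether.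

**Step 5**
Reactants: 8 methyl 2-(hydroxymethyl)prop-2-enoate
Product: 9 methyl 2-{[(tert-butoxycarbonyl)oxy]methyl}prop-2-enoate
Conditions: Boc2O, DMAP (5 mol %), CH2Cl2, 0 °C → rt
Reagents that add atoms: di-tert-butyl dicarbonate, CC(C)(C)OC(=O)OC(=O)OC(C)(C)C
Why: DMAP-catalysed O-acylation turns the allylic alcohol into an allylic carbonate that ionizes readily to a π-allyl donor.

**Step 6**
Reactants: 7 (3R)-4-{[tert-butyl(dimethyl)silyl]oxy}-3-methylbutan-1-ol; 9 methyl 2-{[(tert-butoxycarbonyl)oxy]methyl}prop-2-enoate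
Product: 12 (5R)-5-[(2R)-3-{[tert-butyl(dimethyl)silyl]oxy}-2-methylpropyl]-3-methylideneoxolan-2-one, via aldehyde 10 (not isolated), via hydroxy ester 11 (not isolated)
Conditions: [Ir(cod)Cl]2 (2.5 mol %), (S)-SEGPHOS (5 mol %), 4-chloro-3-nitrobenzoic acid (10 mol %), Cs2CO3 (20 mol %), THF, 90 °C; then CSA (10 mol %), CH2Cl2, 0 °C
Reagents that add atoms: none
Why: Krische-type transfer-hydrogenative carbonyl 2-(alkoxycarbonyl)allylation, in which the chiral iridium π-allyl adds to the transient aldehyde through a closed chair under catalyst control, sets C11a as R, and lactonization of the γ-hydroxy ester closes the α-methylene lactone.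

**Step 7**
Reactants: 12 (5R)-5-[(2R)-3-{[tert-butyl(dimethyl)silyl]oxy}-2-methylpropyl]-3-methylideneoxolan-2-one
Product: 13 (5R)-3-bromo-3-(bromomethyl)-5-[(2R)-3-{[tert-butyl(dimethyl)silyl]oxy}-2-methylpropyl]oxolan-2-one (both C3 epimers)
Conditions: Br2, CH2Cl2, 0 °C → rt, dark
Reagents that add atoms: bromine, BrBr
Why: Ionic addition of bromine across the exocyclic alkene gives the dibromide, whose new C3 centre is removed again in the next step.

**Step 8**
Reactants: 13 (5R)-3-bromo-3-(bromomethyl)-5-[(2R)-3-{[tert-butyl(dimethyl)silyl]oxy}-2-methylpropyl]oxolan-2-one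
Product: 14 (5R)-3-(bromomethyl)-5-[(2R)-3-{[tert-butyl(dimethyl)silyl]oxy}-2-methylpropyl]furan-2(5H)-one
Conditions: DBU (1.05 equiv), THF, −20 → 0 °C, 30 min
Reagents that add atoms: none
Why: E2 dehydrobromination of the tertiary bromide towards the ring CH2 gives the conjugated butenolide that keeps the allylic bromide, and the short cold exposure avoids epimerization at C5 of the butenolide.

**Step 9**
Reactants: 15 (S)-lactic acid
Product: 16 (2S,5S)-2-tert-butyl-5-methyl-1,3-dioxolan-4-one
Conditions: pivalaldehyde, TsOH (cat.), H2SO4 (cat.), pentane, reflux (Dean–Stark); crystallization from pentane at −78 °C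
Reagents that add atoms: pivalaldehyde, CC(C)(C)C=O
Why: Seebach acetalization gives mainly the cis dioxolanone, which is enriched by crystallization and stores the lactate chirality in the acetal centre.

**Step 10**
Reactants: 16 (2S,5S)-2-tert-butyl-5-methyl-1,3-dioxolan-4-one
Product: 18 (2S,5R)-2-tert-butyl-5-methyl-5-(prop-2-en-1-yl)-1,3-dioxolan-4-one, via lithium enolate 17 (not isolated)
Conditions: LiN(iPr)2, THF, −78 °C; allyl bromide, −78 → −30 °C
Reagents that add atoms: allyl bromide, C=CCBr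
Why: Seebach self-regeneration of stereocentres: the planar enolate is allylated anti to the tert-butyl group, which builds the quaternary centre (later C6) as R with overall retention.

**Step 11**
Reactants: 18 (2S,5R)-2-tert-butyl-5-methyl-5-(prop-2-en-1-yl)-1,3-dioxolan-4-one
Product: 19 (2R)-2-methylpent-4-ene-1,2-diol
Conditions: LiAlH4, Et2O, 0 °C → rt
Reagents that add atoms: none
Why: Hydride reduction of the lactone carbonyl collapses the acetal (pivalaldehyde is reduced to neopentyl alcohol) and gives the diol with the quaternary centre untouched.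

**Step 12**
Reactants: 19 (2R)-2-methylpent-4-ene-1,2-diol
Product: 20 (2R)-2-hydroxy-2-methylpent-4-enal
Conditions: SO3·pyridine, DMSO, Et3N, CH2Cl2, 0 °C
Reagents that add atoms: none
Why: Parikh–Doering oxidation takes only the primary alcohol to the aldehyde, since the tertiary alcohol cannot be oxidized and no glycol cleavage occurs.

**Step 13**
Reactants: 20 (2R)-2-hydroxy-2-methylpent-4-enal
Product: 21 (3R)-3-methylhex-5-en-1-yn-3-ol
Conditions: dimethyl (1-diazo-2-oxopropyl)phosphonate, K2CO3, MeOH, 0 °C → rt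
Reagents that add atoms: dimethyl (1-diazo-2-oxopropyl)phosphonate, COP(=O)(OC)C(=[N+]=[N-])C(C)=O
Why: Seyferth–Gilbert homologation with the Ohira–Bestmann reagent converts the aldehyde, which has no α-hydrogen and cannot epimerize, into the terminal alkyne that masks the C7 ketone.

**Step 14**
Reactants: 21 (3R)-3-methylhex-5-en-1-yn-3-ol
Product: 22 (3R)-3-methylhex-5-en-1-yn-3-yl acetate
Conditions: Ac2O, Et3N, DMAP (20 mol %), CH2Cl2, rt
Reagents that add atoms: acetic anhydride, CC(=O)OC(C)=O
Why: DMAP-catalysed acylation works on this tertiary propargylic alcohol because the alkyne makes it sterically accessible, and the C–O bond is not broken.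

**Step 15**
Reactants: 22 (3R)-3-methylhex-5-en-1-yn-3-yl acetate
Product: 24 (3R)-3-methyl-5-oxopent-1-yn-3-yl acetate, via secondary ozonide 23 (not isolated)
Conditions: O3, CH2Cl2, −78 °C (stopped at first excess); PPh3, −78 °C → rt; used crude
Reagents that add atoms: ozone, [O-][O+]=O
Why: Ozonolysis is chemoselective for the alkene over the much less reactive alkyne, and the neutral phosphine work-up keeps the β-acetoxy aldehyde from eliminating.

**Step 16**
Reactants: 14 (5R)-3-(bromomethyl)-5-[(2R)-3-{[tert-butyl(dimethyl)silyl]oxy}-2-methylpropyl]furan-2(5H)-one; 24 (3R)-3-methyl-5-oxopent-1-yn-3-yl acetate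
Product: 26 (3R,5S)-5-{(2R,3R)-2-[(2R)-3-{[tert-butyl(dimethyl)silyl]oxy}-2-methylpropyl]-4-methylidene-5-oxooxolan-3-yl}-5-hydroxy-3-methylpent-1-yn-3-yl acetate, via allylzinc bromide 25 (not isolated)
Conditions: Zn dust, THF–sat. aq NH4Cl, 0 °C → rt
Reagents that add atoms: none
Why: Zinc Barbier allylation (SE2′) through a six-membered chair: the aldehyde adds to the butenolide face opposite the C11a side chain (trans lactone, C3a) with its residue equatorial on the ring-locked E-type allyl unit (anti adduct, C4 S), while the alkyne and acetate are inert and no ketone is present to compete.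

**Step 17**
Reactants: 26 (Barbier adduct, as named in step 16)
Product: 28 (1S,3R)-3-(acetyloxy)-1-{(2R,3S)-2-[(2R)-3-{[tert-butyl(dimethyl)silyl]oxy}-2-methylpropyl]-4-methylidene-5-oxooxolan-3-yl}-3-methylpent-4-yn-1-yl (2Z)-2-methylbut-2-enoate, via mixed anhydride 27 (not isolated)
Conditions: angelic acid, 2,4,6-trichlorobenzoyl chloride, Et3N, toluene, rt; then 26, 80 °C
Reagents that add atoms: angelic acid, C/C=C(/C)C(=O)O
Why: Yamaguchi-type mixed-anhydride esterification run without DMAP transfers the angeloyl group to the hindered C4 alcohol with retention at carbon and without Z to E isomerization.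

**Step 18**
Reactants: 28 (angelate silyl ether, as named in step 17)
Product: 29 (1S,3R)-3-(acetyloxy)-1-{(2R,3S)-2-[(2R)-3-hydroxy-2-methylpropyl]-4-methylidene-5-oxooxolan-3-yl}-3-methylpent-4-yn-1-yl (2Z)-2-methylbut-2-enoate
Conditions: HF·pyridine, THF–pyridine, 0 °C → rt
Reagents that add atoms: none
Why: Fluoride-driven desilylation under buffered acidic conditions frees the primary alcohol and leaves the acetate, angelate, lactone and alkyne alone.

**Step 19**
Reactants: 29 (primary alcohol, as named in step 18)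
Product: 30 (1S,3R)-3-(acetyloxy)-5-bromo-1-{(2R,3S)-2-[(2R)-3-hydroxy-2-methylpropyl]-4-methylidene-5-oxooxolan-3-yl}-3-methylpent-4-yn-1-yl (2Z)-2-methylbut-2-enoate
Conditions: NBS, AgNO3 (10 mol %), acetone, rt, dark
Reagents that add atoms: N-bromosuccinimide, O=C1CCC(=O)N1Br
Why: Silver-catalysed electrophilic bromination of the terminal alkyne (through the silver acetylide) gives the 1-bromoalkyne and does not touch the electron-poor alkenes.

**Step 20**
Reactants: 30 (bromoalkyne, as named in step 19)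
Product: 31 (1S,3R)-3-(acetyloxy)-5-bromo-1-{(2R,3S)-2-[(2R)-3-hydroxy-2-methylpropyl]-4-methylidene-5-oxooxolan-3-yl}-3-methyl-4-oxopentyl (2Z)-2-methylbut-2-enoate
Conditions: Ph3PAuNTf2 (5 mol %), 1,4-dioxane–H2O (10:1), 40 °C
Reagents that add atoms: water, O
Why: Gold-catalysed hydration of the 1-bromoalkyne, helped by 5-exo participation of the neighbouring acetate carbonyl, puts the oxygen on C7 and gives the α-bromomethyl ketone with the acetate back on C6.

**Step 21**
Reactants: 31 (bromoketone alcohol, as named in step 20)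
Product: 32 (1S,3R)-3-(acetyloxy)-5-bromo-3-methyl-1-{(2R,3S)-4-methylidene-2-[(2R)-2-methyl-3-oxopropyl]-5-oxooxolan-3-yl}-4-oxopentyl (2Z)-2-methylbut-2-enoate
Conditions: Dess–Martin periodinane, NaHCO3, CH2Cl2, 0 °C → rt; used at once
Reagents that add atoms: none
Why: Dess–Martin oxidation under buffered neutral conditions gives the α-branched aldehyde without epimerizing C10 or disturbing the bromoketone.

**Step 22**
Reactants: 32 (bromoketo aldehyde, as named in step 21)
Product: 34 (3aS,4S,6R,9S,10R,11aR)-6-(acetyloxy)-9-hydroxy-6,10-dimethyl-3-methylidene-2,7-dioxododecahydrocyclodeca[b]furan-4-yl (2Z)-2-methylbut-2-enoate (CNP0141210.6), via samarium enolate 33 (not isolated)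
Conditions: SmI2 (0.1 M in THF, 2.1 equiv) added dropwise to 32 (2 mM in THF), −78 °C; sat. aq NH4Cl at −78 °C
Reagents that add atoms: none
Why: In this Reformatsky-type intramolecular aldol macrocyclization the C–Br bond is reduced far faster than the aldehyde, enoates or acetoxy ketone, and the trivalent samarium enolate adds to the aldehyde through a chelated chair; my working model is that the ring holds C11 gauche to the forming bond so that the C10 methyl sits anti to the incoming carbon, which would give the 9S (9,10-anti) alcohol.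

## Compound list

1 | (4S)-4-benzyl-3-propanoyl-1,3-oxazolidin-2-one | CCC(=O)N1[C@@H](Cc2ccccc2)COC1=O | starting material
2 | sodium (Z)-enolate of 1 | C/C=C(\[O-])N1[C@@H](Cc2ccccc2)COC1=O.[Na+] | intermediate
3 | (4S)-4-benzyl-3-[(2R)-2-methylpent-4-enoyl]-1,3-oxazolidin-2-one | C=CC[C@@H](C)C(=O)N1[C@@H](Cc2ccccc2)COC1=O | intermediate
4 | (2R)-2-methylpent-4-en-1-ol | C=CC[C@@H](C)CO | intermediate
5 | tert-butyl(dimethyl){[(2R)-2-methylpent-4-en-1-yl]oxy}silane | C=CC[C@@H](C)CO[Si](C)(C)C(C)(C)C | intermediate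
6 | 3-[(2R)-3-{[tert-butyl(dimethyl)silyl]oxy}-2-methylpropyl]-1,2,4-trioxolane (secondary ozonide of 5) | O1OC(C[C@@H](C)CO[Si](C)(C)C(C)(C)C)OC1 | intermediate
7 | (3R)-4-{[tert-butyl(dimethyl)silyl]oxy}-3-methylbutan-1-ol | OCC[C@@H](C)CO[Si](C)(C)C(C)(C)C | intermediate
8 | methyl 2-(hydroxymethyl)prop-2-enoate | C=C(CO)C(=O)OC | starting material
9 | methyl 2-{[(tert-butoxycarbonyl)oxy]methyl}prop-2-enoate | C=C(COC(=O)OC(C)(C)C)C(=O)OC | intermediate
10 | (3R)-4-{[tert-butyl(dimethyl)silyl]oxy}-3-methylbutanal | O=CC[C@@H](C)CO[Si](C)(C)C(C)(C)C | intermediate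
11 | methyl (4R,6R)-7-{[tert-butyl(dimethyl)silyl]oxy}-4-hydroxy-6-methyl-2-methylideneheptanoate | C=C(C[C@H](O)C[C@@H](C)CO[Si](C)(C)C(C)(C)C)C(=O)OC | intermediate
12 | (5R)-5-[(2R)-3-{[tert-butyl(dimethyl)silyl]oxy}-2-methylpropyl]-3-methylideneoxolan-2-one | C=C1C[C@@H](C[C@@H](C)CO[Si](C)(C)C(C)(C)C)OC1=O | intermediate
13 | (5R)-3-bromo-3-(bromomethyl)-5-[(2R)-3-{[tert-butyl(dimethyl)silyl]oxy}-2-methylpropyl]oxolan-2-one (C3 epimers) | O=C1O[C@H](C[C@@H](C)CO[Si](C)(C)C(C)(C)C)CC1(Br)CBr | intermediate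
14 | (5R)-3-(bromomethyl)-5-[(2R)-3-{[tert-butyl(dimethyl)silyl]oxy}-2-methylpropyl]furan-2(5H)-one | O=C1O[C@H](C[C@@H](C)CO[Si](C)(C)C(C)(C)C)C=C1CBr | intermediate
15 | (S)-lactic acid | C[C@H](O)C(=O)O | starting material
16 | (2S,5S)-2-tert-butyl-5-methyl-1,3-dioxolan-4-one | CC(C)(C)[C@@H]1OC(=O)[C@H](C)O1 | intermediate
17 | lithium (2S)-2-tert-butyl-5-methyl-1,3-dioxol-4-olate (enolate of 16) | CC(C)(C)[C@@H]1OC([O-])=C(C)O1.[Li+] | intermediate
18 | (2S,5R)-2-tert-butyl-5-methyl-5-(prop-2-en-1-yl)-1,3-dioxolan-4-one | CC(C)(C)[C@@H]1OC(=O)[C@](CC=C)(C)O1 | intermediate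
19 | (2R)-2-methylpent-4-ene-1,2-diol | OC[C@](C)(O)CC=C | intermediate
20 | (2R)-2-hydroxy-2-methylpent-4-enal | O=C[C@](C)(O)CC=C | intermediate
21 | (3R)-3-methylhex-5-en-1-yn-3-ol | C#C[C@](C)(O)CC=C | intermediate
22 | (3R)-3-methylhex-5-en-1-yn-3-yl acetate | C#C[C@](C)(OC(C)=O)CC=C | intermediate
23 | (2R)-2-methyl-1-(1,2,4-trioxolan-3-yl)but-3-yn-2-yl acetate (secondary ozonide of 22) | C#C[C@](C)(OC(C)=O)CC1OCOO1 | intermediate
24 | (3R)-3-methyl-5-oxopent-1-yn-3-yl acetate | C#C[C@](C)(OC(C)=O)CC=O | intermediate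
25 | {[(5R)-5-[(2R)-3-{[tert-butyl(dimethyl)silyl]oxy}-2-methylpropyl]-2-oxo-2,5-dihydrofuran-3-yl]methyl}zinc bromide | O=C1O[C@H](C[C@@H](C)CO[Si](C)(C)C(C)(C)C)C=C1C[Zn]Br | intermediate
26 | (3R,5S)-5-{(2R,3R)-2-[(2R)-3-{[tert-butyl(dimethyl)silyl]oxy}-2-methylpropyl]-4-methylidene-5-oxooxolan-3-yl}-5-hydroxy-3-methylpent-1-yn-3-yl acetate | C=C1C(=O)O[C@H](C[C@@H](C)CO[Si](C)(C)C(C)(C)C)[C@H]1[C@@H](O)C[C@@](C)(OC(C)=O)C#C | intermediate
27 | (2Z)-2-methylbut-2-enoic 2,4,6-trichlorobenzoic anhydride | C/C=C(/C)C(=O)OC(=O)c1c(Cl)cc(Cl)cc1Cl | intermediate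
28 | (1S,3R)-3-(acetyloxy)-1-{(2R,3S)-2-[(2R)-3-{[tert-butyl(dimethyl)silyl]oxy}-2-methylpropyl]-4-methylidene-5-oxooxolan-3-yl}-3-methylpent-4-yn-1-yl (2Z)-2-methylbut-2-enoate | C=C1C(=O)O[C@H](C[C@@H](C)CO[Si](C)(C)C(C)(C)C)[C@H]1[C@@H](OC(=O)/C(C)=C\C)C[C@@](C)(OC(C)=O)C#C | intermediate
29 | (1S,3R)-3-(acetyloxy)-1-{(2R,3S)-2-[(2R)-3-hydroxy-2-methylpropyl]-4-methylidene-5-oxooxolan-3-yl}-3-methylpent-4-yn-1-yl (2Z)-2-methylbut-2-enoate | C=C1C(=O)O[C@H](C[C@@H](C)CO)[C@H]1[C@@H](OC(=O)/C(C)=C\C)C[C@@](C)(OC(C)=O)C#C | intermediate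
30 | (1S,3R)-3-(acetyloxy)-5-bromo-1-{(2R,3S)-2-[(2R)-3-hydroxy-2-methylpropyl]-4-methylidene-5-oxooxolan-3-yl}-3-methylpent-4-yn-1-yl (2Z)-2-methylbut-2-enoate | C=C1C(=O)O[C@H](C[C@@H](C)CO)[C@H]1[C@@H](OC(=O)/C(C)=C\C)C[C@@](C)(OC(C)=O)C#CBr | intermediate
31 | (1S,3R)-3-(acetyloxy)-5-bromo-1-{(2R,3S)-2-[(2R)-3-hydroxy-2-methylpropyl]-4-methylidene-5-oxooxolan-3-yl}-3-methyl-4-oxopentyl (2Z)-2-methylbut-2-enoate | C=C1C(=O)O[C@H](C[C@@H](C)CO)[C@H]1[C@@H](OC(=O)/C(C)=C\C)C[C@@](C)(OC(C)=O)C(=O)CBr | intermediate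
32 | (1S,3R)-3-(acetyloxy)-5-bromo-3-methyl-1-{(2R,3S)-4-methylidene-2-[(2R)-2-methyl-3-oxopropyl]-5-oxooxolan-3-yl}-4-oxopentyl (2Z)-2-methylbut-2-enoate | C=C1C(=O)O[C@H](C[C@@H](C)C=O)[C@H]1[C@@H](OC(=O)/C(C)=C\C)C[C@@](C)(OC(C)=O)C(=O)CBr | intermediate
33 | diiodosamarium enolate of 32 (O-bound at C7, trivalent samarium) | C=C1C(=O)O[C@H](C[C@@H](C)C=O)[C@H]1[C@@H](OC(=O)/C(C)=C\C)C[C@@](C)(OC(C)=O)C(=C)O[Sm](I)I | intermediate
34 | (3aS,4S,6R,9S,10R,11aR)-6-(acetyloxy)-9-hydroxy-6,10-dimethyl-3-methylidene-2,7-dioxododecahydrocyclodeca[b]furan-4-yl (2Z)-2-methylbut-2-enoate (CNP0141210.6) | C=C1C(=O)O[C@@H]2C[C@@H](C)[C@@H](O)CC(=O)[C@](C)(OC(C)=O)C[C@H](OC(=O)/C(C)=C\C)[C@@H]12 | target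

## Step count and risks

Total step count: 22. Longest linear sequence: 14 steps (steps 1–4, 6–8 and 16–22; the branch 9–15 followed by 16–22 is equally long).

**Step 22 (samarium aldol ring closure).** Risks are simple reduction of the bromoketone, oligomers, and the wrong configuration at C9, because the facial preference comes only from a conformational model of the ring-forming transition state. The fallback sets out from 32 and comes back at 34. The closure is run as written, whatever the C9 ratio. The mixture of 34 and the (9R)-epimer of 34 F1 is oxidized with Dess–Martin periodinane to the macrocyclic 7,9-dione F2. The less hindered C9 carbonyl (C7 is shielded by the quaternary C6) is then reduced under reagent control with (R)-2-methyl-CBS-oxazaborolidine and catecholborane at −78 °C. The antipode is chosen on the assumption that the branched C10 side acts as the large group. This takes stereocontrol out of the ring closure and gives 34.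

**Step 16 (zinc Barbier coupling).** Risks are loss of acetic acid from the β-acetoxy aldehyde 24 in the aqueous medium, protonation of the allylzinc, and a lower diastereomer ratio than expected. The fallback sets out from 14 and comes back at 26. Borylation of 14 with B2pin2 and Pd2(dba)3 (zerovalent palladium) in toluene gives the allylboronate pinacol ester of 14 F3. F3 adds to 24 in dry toluene at 60 °C through the same closed chair, without water or metal salts, to give the pinacol boronate ester of 26 F4. Triethanolamine work-up then frees 26.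

**Step 17 (angeloylation).** Risks are a slow reaction at the hindered C4 alcohol, Z to E isomerization to the tiglate, and acetyl migration from O6 to O4 at 80 °C. The fallback sets out from 26 and comes back at 28. Esterification of 26 with 2-[bis(2,2,2-trifluoroethoxy)phosphoryl]propanoic acid (DCC, DMAP cat., CH2Cl2, 0 °C) gives the phosphonopropanoate of 26 F5. A Still–Gennari olefination of F5 (KN(SiMe3)2, 18-crown-6, THF, −78 °C; acetaldehyde) builds the Z-configured 2-methylbut-2-enoate on the ester and gives 28 without any angelic acid derivative being heated.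

## Further compounds

F1 | step 22 | (9R)-epimer of 34 | C=C1C(=O)O[C@@H]2C[C@@H](C)[C@H](O)CC(=O)[C@](C)(OC(C)=O)C[C@H](OC(=O)/C(C)=C\C)[C@@H]12
F2 | step 22 | macrocyclic 7,9-dione (9-oxo analogue of 34) | C=C1C(=O)O[C@@H]2C[C@@H](C)C(=O)CC(=O)[C@](C)(OC(C)=O)C[C@H](OC(=O)/C(C)=C\C)[C@@H]12
F3 | step 16 | allylboronate pinacol ester of 14, (5R)-5-[(2R)-3-{[tert-butyl(dimethyl)silyl]oxy}-2-methylpropyl]-3-[(4,4,5,5-tetramethyl-1,3,2-dioxaborolan-2-yl)methyl]furan-2(5H)-one | O=C1O[C@H](C[C@@H](C)CO[Si](C)(C)C(C)(C)C)C=C1CB1OC(C)(C)C(C)(C)O1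
F4 | step 16 | pinacol boronate ester of 26 (O4–B) | C=C1C(=O)O[C@H](C[C@@H](C)CO[Si](C)(C)C(C)(C)C)[C@H]1[C@@H](OB2OC(C)(C)C(C)(C)O2)C[C@@](C)(OC(C)=O)C#C
F5 | step 17 | phosphonopropanoate of 26, 2-[bis(2,2,2-trifluoroethoxy)phosphoryl]propanoate ester at O4 | C=C1C(=O)O[C@H](C[C@@H](C)CO[Si](C)(C)C(C)(C)C)[C@H]1[C@@H](OC(=O)C(C)P(=O)(OCC(F)(F)F)OCC(F)(F)F)C[C@@](C)(OC(C)=O)C#C
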